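- The epsilon run charges 44 mM of X against 28 mM in the theta run, yet after 40.0 min the two show X at 33% and 35% of their charges, and Q at 61% and 61%.

| setting | theta | epsilon | Friday's | Tuesday's | Saturday's |
|---|---|---|---|---|---|
| X | 28 mM | 44 mM | 20 mM | 20 mM | 20 mM |
| E | 11 mM (held) | 11 mM (held) | 11 mM (held) | 11 mM (held) | 11 mM (held) |
| remark | run made earlier | run made earlier |  |  |  |
| time |  |  | 2.0 h | 2.5 h | 3.0 h |

| run | time / min | Q / % | X / % | G / % |
|---|---|---|---|---|
| theta | 20.0 | 39 | 58 | 6 |
| theta | 40.0 | 61 | 33 | 8 |
| theta | 60.0 | 73 | 18 | 4 |
| theta | 80.0 | 83 | 11 | 7 |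
| theta | 90.0 | 85 | 5 | 7 |
| epsilon | 8.00 | 18 | 84 | 3 |
| epsilon | 25.0 | 44 | 49 | 3 |
| epsilon | 40.0 | 61 | 35 | 6 |
| epsilon | 60.0 | 71 | 21 | 5 |
| epsilon | 90.0 | 85 | 7 | 6 |

(readings scatter by 2 percentage points)

* which of these there is most of at the end, counted by the X in it, Friday's (G / X / Q)
* which of these there is most of at the end, counted by the X in it, Tuesday's (G / X / Q)
* which of these there is most of at the end, counted by the X in it, Saturday's (G / X / Q)
* the largest of these amounts at the end, in percent of the X charged, Friday's
* the largest of these amounts at the end, in percent of the X charged, Tuesday's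
* the largest of these amounts at the end, in percent of the X charged, Saturday's

- what was read earlier has a scatter of 2 percentage points, one standard deviation
- at the start none of E is in solution

- Those numbers go together if the larger charge loses more millimoles per minute but the same fraction, which is first-order decay. Let k_X be the fraction of the remaining X lost per unit time, read from both runs at 60.0 min, where X stands at 18% and 21%: k_X = 0.0273 /min, a reading with the scatter of 2 percentage points, giving a half-life of 25.4 min.
- Carried to the 20 mM flasks, k_X leaves X at 3.78% on Friday's, 1.67% on Tuesday's and 0.735% on Saturday's.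
- G reads 7% and 6% at 90.0 min, about 6.50%. My own reckoning takes Q as the charge less X and G: 89.7%, 91.8% and 92.8%.
- The forecast names Q, Q and Q, with 90%, 91.5% and 92.5%, and states: “The X decay is first order.”
- The flasks give Q as the largest amount, 89.2%, 92.1% and 94.0%, as the forecast said.

    L → J (k = 0.0360 /min)
    X → Q (k = 0.0250 /min)
    E ⇌ L, rate k3*(csat - [L]) (kL = 0.0180 /min)
    X + L ⇌ G (K = 150 /M, k = 1.70 /M/min)

- Friday's and Saturday's differ in time, and between them X falls from 4.97% to 2.14%, a late rate of 0.0141 /min, half of k_X, while G sinks from 5.87% to 3.84%. L, the dissolved E, binds X as G or goes on to the product J, and at the end of Saturday's it stands at 3.78 mM against 11 mM at saturation. The run without the finite pace of the transfer of E to L ends Saturday's with Q at 80.4% rather than 94.0%, the largest single effect among the reasons tried.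
- For a reading of Saturday's at 2.0 h, k_X gives X at 3.78% and Q at 89.7%; the computed flask holds 5.0% and 89.2%.

The earlier runs and the new flask were generated by integration on assumed constants; noise was put on by code.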